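## Retrosynthetic overview

- Locants: C-1 to C-6 are the ring carbons of the target as numbered in its name, C-7 is the exocyclic CH2 carbon. The enabling feature is the cyclohex-3-ene ring itself: C-3=C-4 lies between the two oxygen-bearing carbons C-2 and C-5 and opposite the cis-diol pair C-1/C-6. This is the retron of a [4+2] union of a 1,4-dioxygenated diene (C-2 to C-5) with a cis-enediol dienophile (C-6=C-1, carrying C-7).
- Key disconnection: C-1–C-2 and C-5–C-6, made together by an intramolecular Diels–Alder reaction. The diene is a 2-silyloxyfuran (ring oxygen = later oxygen on C-5; silyloxy carbon = C-2 at the ketone level). The dienophile is a (2R)-2-tert-butyl-1,3-dioxole-4-carboxylate (C-7 at the acid level). One silicon atom links the furan oxygen and the carboxylate as a temporary tether.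
- Ring order: the dioxole comes from methyl (R)-glycerate acetonide, with the chirality relayed to the acetal carbon. The cyclohexene is the only ring built; the oxygen bridge opens in the flask to the cyclohexenone. Sila-ring, γ-lactone and dioxolane are temporary.
- After the key step: lactone-guided reduction of the C-2 ketone sets the last stereocentre and thus the trans relation of the oxygens on C-2 and C-5. LiAlH4 then opens the lactone, three benzoates go on at once, and acid frees the diol.

Key step: step 4

Remark on the chemistry: all starting materials are taken as commercial. CIP descriptors of intermediates change with substituent priorities although the spatial arrangement is kept.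

## Route

Step 1
Reactants: 1 methyl (4R)-2,2-dimethyl-1,3-dioxolane-4-carboxylate; 2 pivalaldehyde
Product: 3 methyl (2R,4R)-2-tert-butyl-1,3-dioxolane-4-carboxylate
Conditions: 2 (excess), TsOH·H2O (cat.), cyclohexane, 60 °C, acetone distilled off; cis isomer separated on silica gel
Reagents that add atoms: pivalaldehyde, CC(C)(C)C=O
Why: Acid-catalysed acetal exchange (transacetalisation), driven by removal of acetone, should give the 2-tert-butyl dioxolane as a cis/trans pair differing only at the new acetal carbon, and separation of the cis isomer 3 (tert-butyl and ester on the same face; the trans isomer is recycled by re-equilibration) fixes that carbon as R by relay from the untouched C-4 centre of 1.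

Step 2
Reactants: 3 methyl (2R,4R)-2-tert-butyl-1,3-dioxolane-4-carboxylate; 4 benzeneselenenyl bromide
Product: 7 methyl (2R)-2-tert-butyl-1,3-dioxole-4-carboxylate, via selenide 5 (not isolated), via selenoxide 6 (not isolated)
Conditions: LiN(iPr)2, THF, −78 °C; 4, −78 °C; then H2O2 (30%), pyridine, CH2Cl2, 0 → 23 °C
Reagents that add atoms: none
Why: Ester enolate α-selenenylation followed by selenoxide syn-elimination toward the only β-hydrogens (on the OCH2 carbon), the known way from 1,3-dioxan-4-ones to dioxinones, should give the enol ether double bond; the former glycerate centre becomes sp2, so the acetal carbon alone carries the chirality on (self-regeneration of stereocentres).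

Step 3
Reactants: 7 methyl (2R)-2-tert-butyl-1,3-dioxole-4-carboxylate
Product: 8 potassium (2R)-2-tert-butyl-1,3-dioxole-4-carboxylate
Conditions: KOSiMe3, Et2O, 23 °C; salt filtered off and dried
Reagents that add atoms: potassium trimethylsilanolate, C[Si](C)(C)[O-].[K+]
Why: Potassium trimethylsilanolate cleaves the methyl ester under anhydrous, non-acidic conditions (nucleophilic demethylation or acyl substitution, both ending in carboxylate and methoxytrimethylsilane), so the acid-labile enol acetal survives and a dry salt is obtained for silylation; the stereocentre is not involved.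

Step 4
Reactants: 8 potassium (2R)-2-tert-butyl-1,3-dioxole-4-carboxylate; 9 diisopropylsilyl bis(trifluoromethanesulfonate); 10 furan-2(5H)-one
Product: 14 (2R,3aS,7R,7aS)-2-tert-butyl-4-oxo-3a,4,7,7a-tetrahydro-1,3-benzodioxole whose O-7 is joined to the 3a-carboxylate through Si(iPr)2, via silyl triflate 11 (not isolated), via tethered silyloxyfuran 12 (not isolated), via oxanorbornene adduct 13 (not isolated)
Conditions: 8, 9, THF/CH2Cl2, −78 °C; then 10, Et3N, −78 → 23 °C; 40 °C; salts filtered off, crude 14 used directly
Reagents that add atoms: diisopropylsilyl bis(trifluoromethanesulfonate), CC(C)[Si](OS(=O)(=O)C(F)(F)F)(OS(=O)(=O)C(F)(F)F)C(C)C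
Why: Proposed new method: the one silicon atom of 9 silylates first carboxylate 8 and then the dienol form of 10, which joins diene and dienophile through an O–Si–O–C(=O) tether (12); the electron-rich 2-silyloxyfuran then adds across the carboxyl-bearing dioxole double bond in an intramolecular Diels–Alder reaction that forms C-2–C-1 and C-5–C-6 at once, the bridgehead silyl ketal of 13 opens by oxygen-assisted cleavage of the C-2–O bridge to the enone, and the C-5 alkoxide takes over the silicon to give 14. The closest known reaction types are intramolecular Diels–Alder/ring-opening cascades of furans tethered through a 2-amino or 2-amido group, temporary silicon-tethered Diels–Alder reactions and intermolecular Diels–Alder reactions of 2-silyloxyfurans; a silyl ester/silyl dienol ether tether has not been shown. The cyclohexene ring closes by suprafacial [4+2] addition, and the transient six-membered sila-ring closes in the fused mode because the tether joins the two carbons that bond to each other (the bridged mode would need a seven-membered ring and mismatched polarity). C-1 and C-6 are set together: their cis oxygens follow from the ring-locked Z-enediol and their absolute configuration from attack on the dioxole face anti to the tert-butyl group of the acetal carbon. C-5 is set by the exo orientation of the tethered carboxyl (same face as the oxygen bridge), which the short fused tether should favour as in other furan cycloadditions tethered at C-2, so that the oxygen on C-5 ends trans to the oxygen on C-6 and cis to C-7. The step needs regioselectivity (tether, matched by polarity: nucleophilic furan terminus to the β-carbon C-6), exo selectivity (tether) and π-facial selectivity (tert-butyl acetal); C-2 leaves the step as a ketone, so the trans-1,4 relation of the allylic oxygens does not depend on the cycloaddition.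

Step 5
Reactants: 14 silylene-bridged enone
Product: 16 (1S,3R,5S,6R)-3-tert-butyl-2,4,11-trioxatricyclo[4.3.2.0^{1,5}]undec-7-ene-9,10-dione, via hydroxy keto acid 15 (not isolated)
Conditions: HF·pyridine, THF, −20 °C; then EDC·HCl, DMAP (cat.), CH2Cl2, 0 °C
Reagents that add atoms: none
Why: Fluoride cleaves both Si–O bonds and carbodiimide activation (Steglich-type lactonisation) at low temperature should close the γ-lactone from the C-5 hydroxyl onto the cis carboxyl before the β-keto acid 15 can decarboxylate; no stereocentre is formed, and only the diastereomer with C-7 and the C-5 oxygen cis can close, so a minor endo adduct from step 4 is purged here.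

Step 6
Reactants: 16 lactone enone
Product: 17 (1R,3R,5S,6R,9R)-3-tert-butyl-9-hydroxy-2,4,11-trioxatricyclo[4.3.2.0^{1,5}]undec-7-en-10-one
Conditions: NaBH4, CeCl3·7H2O, MeOH/CH2Cl2, −78 °C
Reagents that add atoms: none
Why: Luche reduction (1,2-selective for enones): in the rigid 6-oxabicyclo[3.2.1]octenone the face of the C-2 ketone turned toward the one-carbon bridge is screened by the syn-axial acetal oxygen on C-6 and by the dioxolane ring, so hydride should arrive from the lactone side and place the new hydroxyl cis to the oxygen on C-1 (9R), which completes the trans relation of the oxygens on C-2 and C-5.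

Step 7
Reactants: 17 hydroxy lactone
Product: 18 (2R,3aR,4R,7R,7aS)-2-tert-butyl-3a-(hydroxymethyl)-3a,4,7,7a-tetrahydro-1,3-benzodioxole-4,7-diol
Conditions: LiAlH4, THF, 0 → 23 °C; aqueous NaOH work-up
Reagents that add atoms: none
Why: LiAlH4 reduction of the lactone should give the primary alcohol at C-7 and free the C-5 hydroxyl in one operation; the acetal and the isolated double bond are inert to hydride and no stereocentre is touched.

Step 8
Reactants: 18 triol; 19 benzoyl chloride
Product: 20 (2R,3aR,4R,7R,7aS)-3a-[(benzoyloxy)methyl]-2-tert-butyl-3a,4,7,7a-tetrahydro-1,3-benzodioxole-4,7-diyl dibenzoate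
Conditions: 19 (3.6 equiv), pyridine, DMAP (cat.), CH2Cl2, 0 → 40 °C
Reagents that add atoms: benzoyl chloride, O=C(Cl)c1ccccc1
Why: DMAP-catalysed acylation with benzoyl chloride esterifies the primary and the two allylic secondary hydroxyls together; the cis-diol that must stay free is locked in the acetal, so no site selectivity is required.

Step 9
Reactants: 20 tribenzoate acetal
Product: 21 [(1S,2R,5R,6S)-2,5-bis(benzoyloxy)-1,6-dihydroxycyclohex-3-en-1-yl]methyl benzoate (CNP0128482.1)
Conditions: CF3CO2H/H2O (9:1), CH2Cl2, 0 → 23 °C
Reagents that add atoms: none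
Why: Acid-catalysed hydrolysis of the pivalaldehyde acetal liberates the C-1/C-6 cis-diol; benzoates tolerate aqueous trifluoroacetic acid and the allylic C–O bonds are deactivated toward ionisation by the flanking oxygens, so configuration and ester positions should be retained.

## Compound list

1 | methyl (4R)-2,2-dimethyl-1,3-dioxolane-4-carboxylate | COC(=O)[C@H]1COC(C)(C)O1 | starting material
2 | pivalaldehyde (2,2-dimethylpropanal) | CC(C)(C)C=O | starting material
3 | methyl (2R,4R)-2-tert-butyl-1,3-dioxolane-4-carboxylate (cis) | CC(C)(C)[C@@H]1OC[C@H](C(=O)OC)O1 | intermediate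
4 | benzeneselenenyl bromide | Br[Se]c1ccccc1 | starting material
5 | methyl (2R,4S)-2-tert-butyl-4-(phenylselanyl)-1,3-dioxolane-4-carboxylate (selenium trans to tert-butyl expected) | CC(C)(C)[C@@H]1OC[C@]([Se]c2ccccc2)(C(=O)OC)O1 | intermediate
6 | methyl (2R,4S)-2-tert-butyl-4-(phenylseleninyl)-1,3-dioxolane-4-carboxylate (both configurations at selenium) | CC(C)(C)[C@@H]1OC[C@]([Se](=O)c2ccccc2)(C(=O)OC)O1 | intermediate
7 | methyl (2R)-2-tert-butyl-1,3-dioxole-4-carboxylate | CC(C)(C)[C@@H]1OC=C(C(=O)OC)O1 | intermediate
8 | potassium (2R)-2-tert-butyl-1,3-dioxole-4-carboxylate | CC(C)(C)[C@@H]1OC=C(C(=O)[O-])O1.[K+] | intermediate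
9 | diisopropylsilyl bis(trifluoromethanesulfonate) | CC(C)[Si](OS(=O)(=O)C(F)(F)F)(OS(=O)(=O)C(F)(F)F)C(C)C | starting material
10 | furan-2(5H)-one | O=C1OCC=C1 | starting material
11 | diisopropyl[(trifluoromethanesulfonyl)oxy]silyl (2R)-2-tert-butyl-1,3-dioxole-4-carboxylate | CC(C)(C)[C@@H]1OC=C(C(=O)O[Si](C(C)C)(C(C)C)OS(=O)(=O)C(F)(F)F)O1 | intermediate
12 | (furan-2-yloxy)diisopropylsilyl (2R)-2-tert-butyl-1,3-dioxole-4-carboxylate | CC(C)(C)[C@@H]1OC=C(C(=O)O[Si](C(C)C)(C(C)C)Oc2ccco2)O1 | intermediate
13 | intramolecular Diels–Alder adduct of 12: 7-oxanorbornene with the silyloxy oxygen on bridgehead C-2, carboxyl exo, dioxolane endo, tert-butyl anti to the new ring | CC(C)[Si]1(C(C)C)OC(=O)[C@]23O[C@H](C(C)(C)C)O[C@H]2[C@H]4C=C[C@]3(O1)O4 | intermediate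
14 | (2R,3aS,7R,7aS)-2-tert-butyl-4-oxo-3a,4,7,7a-tetrahydro-1,3-benzodioxole whose O-7 is joined to the 3a-carboxylate through Si(iPr)2 | CC(C)[Si]1(C(C)C)OC(=O)[C@]23O[C@H](C(C)(C)C)O[C@H]2[C@H](O1)C=CC3=O | intermediate
15 | (2R,3aS,7R,7aS)-2-tert-butyl-7-hydroxy-4-oxo-3a,4,7,7a-tetrahydro-1,3-benzodioxole-3a-carboxylic acid | OC(=O)[C@]12O[C@H](C(C)(C)C)O[C@H]1[C@H](O)C=CC2=O | intermediate
16 | (1S,3R,5S,6R)-3-tert-butyl-2,4,11-trioxatricyclo[4.3.2.0^{1,5}]undec-7-ene-9,10-dione | O=C1O[C@@H]2C=CC(=O)[C@@]1(O[C@H](C(C)(C)C)O3)[C@H]23 | intermediate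
17 | (1R,3R,5S,6R,9R)-3-tert-butyl-9-hydroxy-2,4,11-trioxatricyclo[4.3.2.0^{1,5}]undec-7-en-10-one | O=C1O[C@@H]2C=C[C@@H](O)[C@@]1(O[C@H](C(C)(C)C)O3)[C@H]23 | intermediate
18 | (2R,3aR,4R,7R,7aS)-2-tert-butyl-3a-(hydroxymethyl)-3a,4,7,7a-tetrahydro-1,3-benzodioxole-4,7-diol | OC[C@@]1(O[C@H](C(C)(C)C)O2)[C@H](O)C=C[C@@H](O)[C@@H]12 | intermediate
19 | benzoyl chloride | O=C(Cl)c1ccccc1 | starting material
20 | (2R,3aR,4R,7R,7aS)-3a-[(benzoyloxy)methyl]-2-tert-butyl-3a,4,7,7a-tetrahydro-1,3-benzodioxole-4,7-diyl dibenzoate | O=C(OC[C@@]1(O[C@H](C(C)(C)C)O2)[C@H](OC(=O)c3ccccc3)C=C[C@@H](OC(=O)c3ccccc3)[C@@H]12)c1ccccc1 | intermediate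
21 | [(1S,2R,5R,6S)-2,5-bis(benzoyloxy)-1,6-dihydroxycyclohex-3-en-1-yl]methyl benzoate (CNP0128482.1) | O=C(OC[C@@]1(O)[C@H](OC(=O)c2ccccc2)C=C[C@@H](OC(=O)c2ccccc2)[C@@H]1O)c1ccccc1 | target

## Step count and risks

Total step count: 9. Longest linear sequence: 9 steps (1 → 21).

**Step 4 (proposed new method).** What may go wrong: unselective silylation that gives symmetrical bis-carboxylate or bis-furyloxy silanes instead of the mixed tether, a cycloaddition too slow at temperatures the silyl ester tolerates, or leakage through the endo mode. The fallback uses known chemistry, sets out from 7 and comes back at 16. A thermal intermolecular Diels–Alder reaction of 7 with commercial (1E,3E)-buta-1,3-diene-1,4-diyl diacetate (toluene, BHT, 140 °C, sealed tube, or 12–15 kbar at 50 °C) is the reaction type by which this diene adds to acrylic esters with the ester endo. Addition anti to the tert-butyl group should give methyl (2R,3aR,4S,7R,7aS)-4,7-bis(acetyloxy)-2-tert-butyl-3a,4,7,7a-tetrahydro-1,3-benzodioxole-3a-carboxylate F1. K2CO3 (cat.) in MeOH at 0 °C removes both acetates, and the hydroxyl on C-5 closes onto the cis ester to give (1R,3R,5S,6R,9S)-3-tert-butyl-9-hydroxy-2,4,11-trioxatricyclo[4.3.2.0^{1,5}]undec-7-en-10-one F2, whose C-2 hydroxyl is still trans to the oxygen on C-1. Dess–Martin periodinane (NaHCO3, CH2Cl2) oxidises this allylic alcohol to 16.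

**Step 6.** What may go wrong: poor facial selectivity of hydride addition, because the torsionally preferred axial attack competes with the sterically preferred attack from the lactone side. The fallback sets out from 16 and comes back at 18. The reduction is run as before; the 9S alcohol that forms is the hydroxy lactone F2 of the first fallback. It is inverted by a Mitsunobu reaction with benzoic acid (PPh3, DIAD, toluene, 0 → 23 °C) to (1R,3R,5S,6R,9R)-3-tert-butyl-10-oxo-2,4,11-trioxatricyclo[4.3.2.0^{1,5}]undec-7-en-9-yl benzoate F3. LiAlH4 then reduces lactone and benzoate together and gives 18. Any 17 formed alongside goes on by the main route.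

**Step 5.** What may go wrong: loss of CO2 from the β-keto acid, or retro-Claisen opening, before the lactone closes. The fallback sets out from 14 and comes back at 17. The ketone is reduced first (NaBH4, CeCl3·7H2O, MeOH/CH2Cl2, −78 °C, where neither the silyl ester nor a liberated keto acid decarboxylates) to the silylene-bridged alcohol (2R,3aR,4R,7R,7aS)-2-tert-butyl-4-hydroxy-3a,4,7,7a-tetrahydro-1,3-benzodioxole with O-7 joined to the 3a-carboxylate through Si(iPr)2, F4. HF·pyridine then frees (2R,3aR,4R,7R,7aS)-2-tert-butyl-4,7-dihydroxy-3a,4,7,7a-tetrahydro-1,3-benzodioxole-3a-carboxylic acid F5, a β-hydroxy acid that cannot decarboxylate, and EDC·HCl/DMAP closes the γ-lactone to 17. Should hydride add with the opposite facial sense in this less rigid ring, the epimer would be handled as in the fallback for step 6.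

## Further compounds

F1 | step 4 | methyl (2R,3aR,4S,7R,7aS)-4,7-bis(acetyloxy)-2-tert-butyl-3a,4,7,7a-tetrahydro-1,3-benzodioxole-3a-carboxylate | COC(=O)[C@]12O[C@H](C(C)(C)C)O[C@H]1[C@H](OC(C)=O)C=C[C@@H]2OC(C)=O
F2 | step 4 | (1R,3R,5S,6R,9S)-3-tert-butyl-9-hydroxy-2,4,11-trioxatricyclo[4.3.2.0^{1,5}]undec-7-en-10-one | O=C1O[C@@H]2C=C[C@H](O)[C@@]1(O[C@H](C(C)(C)C)O3)[C@H]23
F3 | step 6 | (1R,3R,5S,6R,9R)-3-tert-butyl-10-oxo-2,4,11-trioxatricyclo[4.3.2.0^{1,5}]undec-7-en-9-yl benzoate | O=C1O[C@@H]2C=C[C@@H](OC(=O)c4ccccc4)[C@@]1(O[C@H](C(C)(C)C)O3)[C@H]23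
F4 | step 5 | (2R,3aR,4R,7R,7aS)-2-tert-butyl-4-hydroxy-3a,4,7,7a-tetrahydro-1,3-benzodioxole with O-7 joined to the 3a-carboxylate through Si(iPr)2 | CC(C)[Si]1(C(C)C)OC(=O)[C@]23O[C@H](C(C)(C)C)O[C@H]2[C@H](O1)C=C[C@H]3O
F5 | step 5 | (2R,3aR,4R,7R,7aS)-2-tert-butyl-4,7-dihydroxy-3a,4,7,7a-tetrahydro-1,3-benzodioxole-3a-carboxylic acid | OC(=O)[C@]12O[C@H](C(C)(C)C)O[C@H]1[C@H](O)C=C[C@H]2O
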